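Readings and results come from a simulation on assumed constants; the scatter is artificial.

If the second end groups are the limiting reagent in cedar, the plateau measures what share of them reached first end groups.

| flask | first end groups | second end groups | third end groups | remark | time |
|---|---|---|---|---|---|
| cedar | 1 M | 0.98 equiv | 0.25 equiv | the very flask that is asked about, followed so far |  |
| ash | 1 M | 2 equiv | 0.25 equiv | run made earlier |  |
| flask | 1.0 M | 0.980 equiv | 0.250 equiv |  | 15 d |

| run | time / d | first end groups / % | over-reaction product / % |
|---|---|---|---|
| cedar | 0.833 | 31.2 | 35.2 |
| cedar | 1.67 | 24.1 | 59.9 |
| cedar | 2.50 | 22.0 | 69.8 |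
| cedar | 4.00 | 20.9 | 77.5 |
| cedar | 5.00 | 21.4 | 78.8 |
| ash | 1.04 | 1.3 | 63.2 |
| ash | 2.50 | 0 | 93.4 |
| ash | 5.00 | 0.1 | 99.3 |
| ash | 8.00 | 0.5 | 99.5 |
| ash | 10.0 | 0.7 | 100.3 |

(scatter of a reading: 0.5 percentage points)

- part of the first end groups gone at 15 d
- the over-reaction product standing at 15 d, as a percentage of the first end groups charged



Two readings give cedar's conversion by different roads. Its first end groups read 21.4 % at 5.00 d, so 78.6 % has gone, while its over-reaction product reads 78.8 %. These differ by 0.2 percentage points, less than the scatter of 0.5 points. Yet at 0.833 d, 33.6 % of cedar's charge stood in neither reading, so an intermediate was there early and the gap has since closed.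

Product over charge gives 80.4 %: this is the capture share, first end groups converted per second end group charged. Held against ash, the share times its 2 equiv comes to 161 %, more than the charge, and ash's first end groups do read 0.7 % at 10.0 d. Cedar's first end groups moved from 20.9 % to 21.4 % over its last two readings, a step the size of the scatter. We therefore carry the plateau forward and commit to 78.8 % for both answers at 15 d.

The forecast gives 78.8 % for conversion and 79 % for product, on its reading that “The stall looks like exhaustion of the second end groups”.

The flask gives 79.1 % for conversion and 79.1 % for product, with 0 % of its second end groups left at 15 d.

    first end groups + second end groups → links (k = 0.190 /M/h)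
    second end groups + third end groups → links of the second sort (k = 0.370 /M/h)
    2 third end groups → homo dimer (k = 0.290 /M/h)
    links → over-reaction product (k = 0.0500 /h)

At 0.171 d the flask's second end groups were passing into links 4.5 times as fast as into links of the second sort. That ratio belongs to that moment; taken over the whole run, the flask's product per second end group charged is 80.8 %, with 0.189 M of links of the second sort standing at 15.0 d. In a flask like this one but charged with 0.240 equiv of second end groups, the share gives 19.3 %, and that flask's conversion stands at 18.2 %.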